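A flask that spends its reagent is easily over-credited, since the substrate meets less reagent than was charged.

| flask | left-handed substrate | right-handed substrate | reagent | racemization catalyst | remark | time |
|---|---|---|---|---|---|---|
| autumn | 0.25 M | 0.25 M | 0.75 M | 0.45 mM | run made earlier |  |
| summer | 0.25 M | 0.25 M | 0.75 M | 0.91 mM | run made earlier |  |
| midnight | 0.25 M | 0.25 M | 0.75 M | 1.3 mM | run made earlier |  |
| winter | 0.25 M | 0.25 M | 1.1 M | 1.2 mM | run made earlier |  |
| east | 0.25 M | 0.25 M | 1.50 M | 0.60 mM |  | 6.0 min |
| north | 0.25 M | 0.25 M | 0.750 M | 1.2 mM |  | 25 min |

- autumn (time / min: left-handed product / %, left-handed substrate / %): 1.00: 4.5, 45.8; 3.00: 12.3, 42.6; 6.00: 22.4, 38.1; 8.00: 27.2, 34.7; 12.0: 37.1, 30.8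
- summer (time / min: left-handed product / %, left-handed substrate / %): 1.00: 4.7, 47.5; 3.00: 12.0, 43.1; 6.00: 22.2, 38.4; 8.00: 27.7, 36.1; 12.0: 37.2, 30.9
- midnight (time / min: left-handed product / %, left-handed substrate / %): 2.50: 9.9, 44.2; 5.00: 19.0, 39.8; 8.00: 28.2, 35.5; 10.0: 32.5, 32.8; 12.0: 36.9, 31.0
- winter (time / min: left-handed product / %, left-handed substrate / %): 1.00: 6.1, 46.0; 3.00: 17.3, 40.4; 6.00: 30.7, 34.2; 8.00: 37.5, 30.7; 12.0: 49.8, 24.8

(each reading ± 0.3 percentage points)

- reagent is single-handed; left-handed substrate and right-handed substrate are mirror images of each other, charged as a racemate, each of them at the stated concentration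
- the earlier runs were read with a standard deviation of 0.3 percentage points
- the handed part of reagent does not stay in what it makes, so the products of the two hands are mirror images too

1. the winner by amount of left-handed product, in percent of the left-handed substrate and right-handed substrate together charged; "neither" if no more than 2 percentage points parts them (east / north / neither)
2. how much left-handed product is there at the end, in percent of the left-handed substrate and right-handed substrate together charged: east
3. how much left-handed product is there at the end, in percent of the left-handed substrate and right-handed substrate together charged: north

First question: does the racemization catalyst matter here? Going from 0.45 mM in the autumn run to 1.3 mM in the midnight run moves the left-handed product read at 12.0 min from 37.1 % to 36.9 %, a shift of 0.2 percentage points against a scatter of 0.3 points. In the autumn run the left-handed substrate is also about half of the substrate not yet turned into product. So the two hands can be treated as one pool, with s the fraction of it surviving and the rest read as left-handed product.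

Second question: what does the pool feel? If reagent is spent one for one, its mean can be taken as the midpoint between charge and end value, which makes the pool pseudo-first-order. The pool constant is then minus the logarithm of s, divided by mean reagent and time. The last winter reading gives the pool constant 9.81 × 10⁻⁴ M⁻¹ s⁻¹, and the last autumn reading, with less reagent, gives 9.80 × 10⁻⁴ M⁻¹ s⁻¹.

Third question: what do the flasks give? For north, reagent held at its charge would promise 66.8 %. A guessed conversion of 0.5 puts the mean at 0.833 of the charge and gives 60.1 %. That conversion corrects the mean to 0.800 and gives 58.6 %. The same two passes for east give 38.5 %, then 39.1 %. This reckoning puts north ahead of east by 20 points, beyond the margin of 2 points.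

The forecast also names north, with 39 % for east and 57.5 % for north, the latter a little below this reckoning. It rests on the reading that “racemization is not limiting”.

The flasks give north as the winner, with 38.8 % for east and 57.7 % for north.

    reagent → decomposition product (k = 7.42 × 10⁻⁶ s⁻¹)
    reagent + left-handed substrate → left-handed product (k = 0.00205 M⁻¹ s⁻¹)
    left-handed substrate + racemization catalyst ⇌ right-handed substrate + racemization catalyst, rate k3*[racemization catalyst]*[left-handed substrate] forward; the back reaction follows from the equilibrium constant (k = 27.2 M⁻¹ s⁻¹)
    reagent + right-handed substrate → right-handed product (k = 1.82 × 10⁻⁵ M⁻¹ s⁻¹)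

The midpoint reckoning stands 0.9 points above north and 0.30 points above east, less than the gap of 19 points between them. The neighbour of north, charged with 1.3 M of reagent, goes through the same two passes. The guess gives 82.3 %, and the corrected mean of 0.842 of the charge gives 80.0 %. That neighbouring flask holds 78.6 % of left-handed product at the end.

(The earlier runs and the new flask are calculated on assumed constants; noise was put on by code.)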